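Labdane numbering is used throughout (C19 = carboxyl carbon on C4, C20 = methyl on C10, C17 = methylidene carbon on C8, C15 = acetoxy-bearing carbon).

**Plan**
- Cuts: the acetate and the C8=C17 methylidene come off last (Wittig on an 8-ketone). Ring A is then cut at C1–C10 and C2–C3, which removes C1–C2 as phenyl vinyl sulfone and leaves a ring-B methylidenecyclohexane carrying a 2-methylmalondialdehyde on C5. The side chain is cut at C9–C11.
- Enabling feature: C10 is a ring-fusion carbon that bears a methyl group (C20), so it can arise as a tertiary radical from a C10=C20 methylidene on ring B. C3 lies three bonds away (C10–C5–C4–C3) as a formyl group on the quaternary C4, so a two-carbon radical acceptor bridges C10 and C3 and closes ring A.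
- Forward order: ring B first (asymmetric allylic alkylation of cyclohexenyl acetate with methylmalonate, enone formation, Negishi coupling of the side chain, deconjugation to the methylidene), then ring A by the radical–polar annulation, then Julia elimination, hydrogenation, methylenation and acetylation.
- Stereochemistry: C13 comes from methyl (R)-3-methylglutarate; C5 from the ligand-controlled allylic alkylation; C9 from kinetic protonation (and it is the thermodynamic epimer at the 8-ketone stage); C10 and C4 are set in the key step relative to C5.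

Key step: step 14

Assumption: the (S,S)-antipode of the bisphosphine ligand is taken to give the (R)-configured product 8, by analogy with the usual sense for malonates and cyclohex-2-enyl acetate; if the sense is the reverse, the (R,R)-ligand is used and nothing else changes.

**Step 1**
Reactants: 1 methyl (R)-3-methylglutarate
Product: 2 methyl (3R)-5-hydroxy-3-methylpentanoate
Conditions: BH3·SMe2, THF, 0 °C to rt; MeOH quench
Reagents that add atoms: none
Why: Chemoselective borane reduction of the free carboxylic acid beside the methyl ester differentiates the two chain ends and does not touch the stereocenter that becomes C13.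

**Step 2**
Reactants: 2 methyl (3R)-5-hydroxy-3-methylpentanoate
Product: 3 methyl (3R)-5-(tert-butyldimethylsilyloxy)-3-methylpentanoate
Conditions: t-BuMe2SiCl, imidazole, DMF, 0 °C to rt
Reagents that add atoms: tert-butyldimethylsilyl chloride, CC(C)(C)[Si](C)(C)Cl
Why: Silyl ether protection of the primary alcohol, done directly so that the hydroxy ester cannot lactonize; no stereocenter is touched.

**Step 3**
Reactants: 3 methyl (3R)-5-(tert-butyldimethylsilyloxy)-3-methylpentanoate
Product: 4 (3S)-5-(tert-butyldimethylsilyloxy)-3-methylpentan-1-ol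
Conditions: i-Bu2AlH (2.2 equiv), CH2Cl2, −78 to 0 °C
Reagents that add atoms: none
Why: Aluminium hydride reduction of the ester to the primary alcohol; the descriptor changes only by priority, not in space.

**Step 4**
Reactants: 4 (3S)-5-(tert-butyldimethylsilyloxy)-3-methylpentan-1-ol
Product: 5 tert-butyl{[(3R)-5-iodo-3-methylpentyl]oxy}dimethylsilane
Conditions: I2, PPh3, imidazole, CH2Cl2, 0 °C
Reagents that add atoms: iodine, [I][I]
Why: Appel-type iodination of a primary alcohol under neutral conditions that the silyl ether tolerates.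

**Step 5**
Reactants: 6 rac-cyclohex-2-en-1-yl acetate; 7 dimethyl methylmalonate
Product: 8 dimethyl 2-[(1R)-cyclohex-2-en-1-yl]-2-methylmalonate
Conditions: [Pd(C3H5)Cl]2 (2.5 mol %), (1S,2S)-N,N′-bis[2-(diphenylphosphino)benzoyl]cyclohexane-1,2-diamine (7.5 mol %), N,O-bis(trimethylsilyl)acetamide, KOAc (cat.), CH2Cl2, rt
Reagents that add atoms: none
Why: Tsuji–Trost asymmetric allylic alkylation, in which both enantiomers of 6 ionize to one meso π-allyl palladium complex and the chiral ligand steers the malonate to one of the two enantiotopic termini, which sets C5.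

**Step 6**
Reactants: 8 dimethyl 2-[(1R)-cyclohex-2-en-1-yl]-2-methylmalonate
Product: 9 dimethyl 2-methyl-2-[(1R)-4-oxocyclohex-2-en-1-yl]malonate
Conditions: Pd(OH)2/C (cat.), t-BuOOH, K2CO3, CH2Cl2, 0 °C to rt
Reagents that add atoms: tert-butyl hydroperoxide, CC(C)(C)OO
Why: Radical allylic oxidation of a cyclohexene to the enone, expected at the C8 methylene because the other allylic position (C5–H) is shielded by the quaternary malonate carbon; C5 is not touched.

**Step 7**
Reactants: 9 dimethyl 2-methyl-2-[(1R)-4-oxocyclohex-2-en-1-yl]malonate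
Product: 11 dimethyl 2-methyl-2-[(1R)-2-methyl-4-oxocyclohex-2-en-1-yl]malonate, via trimethylsilyl enol ether 10 (not isolated)
Conditions: MeMgBr, CuI (10 mol %), Me3SiCl, THF, −78 °C; then Pd(OAc)2 (1.05 equiv), MeCN, rt
Reagents that add atoms: methylmagnesium bromide, C[Mg]Br
Why: Copper-catalysed 1,4-addition anti to the C5 substituent with silyl trapping, then Saegusa–Ito dehydrogenation, which removes the transient C10 stereocenter again and leaves the β-methyl enone with C5 unchanged.

**Step 8**
Reactants: 11 dimethyl 2-methyl-2-[(1R)-2-methyl-4-oxocyclohex-2-en-1-yl]malonate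
Product: 12 dimethyl 2-[(1S)-3-iodo-2-methyl-4-oxocyclohex-2-en-1-yl]-2-methylmalonate
Conditions: I2, PhI(O2CCF3)2, pyridine, CH2Cl2, rt
Reagents that add atoms: iodine, [I][I]
Why: α-Iodination of the enone by amine conjugate addition, iodination and elimination; the C5 descriptor changes only because iodine alters the priorities.

**Step 9**
Reactants: 12 dimethyl 2-[(1S)-3-iodo-2-methyl-4-oxocyclohex-2-en-1-yl]-2-methylmalonate; 5 tert-butyl{[(3R)-5-iodo-3-methylpentyl]oxy}dimethylsilane
Product: 14 dimethyl 2-[(1R)-3-[(3S)-5-(tert-butyldimethylsilyloxy)-3-methylpentyl]-2-methyl-4-oxocyclohex-2-en-1-yl]-2-methylmalonate, via alkylzinc iodide 13 (not isolated)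
Conditions: Zn dust, LiCl, THF, 40 °C (5 to 13); then 12, PdCl2(dppf) (5 mol %), THF/DMA, rt to 50 °C
Reagents that add atoms: none
Why: Negishi sp2–sp3 coupling of an α-iodoenone with a primary alkylzinc reagent, in which the bidentate phosphine suppresses β-hydride elimination and the esters, enone and silyl ether are tolerated; C9–C11 is formed without touching C5 or C13.

**Step 10**
Reactants: 14 the 2-alkyl-3-methyl enone
Product: 16 dimethyl 2-[(1R,3R)-3-[(3S)-5-(tert-butyldimethylsilyloxy)-3-methylpentyl]-2-methylidene-4-oxocyclohexyl]-2-methylmalonate, via potassium dienolate 15 (not isolated)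
Conditions: KOt-Bu, t-BuOH/THF, 0 °C; then inverse addition to cold 10% aq. AcOH
Reagents that add atoms: none
Why: Base-mediated deconjugation through the extended dienolate and kinetic α-protonation: allylic strain with the C10 methyl holds the bulky C5 substituent pseudoaxial, so C5–H lies in the enone plane and only a C20 hydrogen should be removed, and the proton should then enter C9 anti to that substituent, placing the side chain cis to it.

**Step 11**
Reactants: 16 the β,γ-unsaturated ketone
Product: 17 dimethyl 2-[(6R,8R)-6-[(3S)-5-(tert-butyldimethylsilyloxy)-3-methylpentyl]-7-methylidene-1,4-dioxaspiro[4.5]decan-8-yl]-2-methylmalonate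
Conditions: (Me3SiOCH2)2, Me3SiOTf (cat.), CH2Cl2, −78 °C
Reagents that add atoms: 1,2-bis(trimethylsilyloxy)ethane, C[Si](C)(C)OCCO[Si](C)(C)C
Why: Aprotic silyl-triflate-catalysed ketalization at low temperature, a method that does not move β,γ-double bonds or epimerize the α-carbon, so C9 and the methylidene are kept.

**Step 12**
Reactants: 17 the ketal diester
Product: 18 2-[(6R,8R)-6-[(3S)-5-(tert-butyldimethylsilyloxy)-3-methylpentyl]-7-methylidene-1,4-dioxaspiro[4.5]decan-8-yl]-2-methylpropane-1,3-diol
Conditions: LiAlH4, THF, 0 °C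
Reagents that add atoms: none
Why: Hydride reduction of both esters to the symmetrical 1,3-diol, which keeps C4 free of stereochemistry; ketal, silyl ether and alkene are inert.

**Step 13**
Reactants: 18 the 1,3-diol
Product: 19 2-[(6R,8R)-6-[(3S)-5-(tert-butyldimethylsilyloxy)-3-methylpentyl]-7-methylidene-1,4-dioxaspiro[4.5]decan-8-yl]-2-methylpropanedial
Conditions: (COCl)2, DMSO, CH2Cl2, −78 °C; Et3N
Reagents that add atoms: none
Why: Swern oxidation of a neopentyl 1,3-diol to the non-enolizable 2,2-disubstituted malondialdehyde, with no OH group left in the molecule.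

**Step 14**
Reactants: 19 the methylidene dialdehyde; 20 phenyl vinyl sulfone
Product: 22 15-(tert-butyldimethylsilyloxy)-8,8-ethylenedioxy-3-hydroxy-2-(phenylsulfonyl)-17-norlabdan-19-al, via sulfonyl carbanion 21 (not isolated)
Conditions: Fe(acac)3 (30 mol %), PhSiH2(Oi-Pr) (2 equiv), 20 (3 equiv), THF, 0 °C to rt; aqueous work-up
Reagents that add atoms: none
Why: Proposed new method: hydrogen-atom transfer from an iron hydride to the C10=C20 methylidene (the only electron-rich alkene) gives the tertiary C10 radical and the C20 methyl, this radical adds to phenyl vinyl sulfone (C1–C10), the α-sulfonyl radical is reduced by ferrous iron to the carbanion, and the carbanion closes ring A on one formyl group (C2–C3) in a 6-exo-trig aldol whose alkoxide returns the iron to the cycle; the closest known reaction types are the iron-hydride reductive olefin coupling with vinyl sulfones and the hydrogen-atom-transfer-initiated conjugate addition–aldol annulation of alkenyl aldehydes with enones. C10 is set because the acceptor should approach the planar radical on the face opposite the two cis substituents that flank it (the C4 carbon on C5 and the side chain on C9), which puts C1 trans to both and the new methyl axial, so that ring A closes as the trans-decalin. C4 is set in the ring closure by the choice between the two diastereotopic formyl groups: in the chair transition state the group left on C4 that sits 1,3-diaxial to the C20 methyl should be the small formyl and not the methyl, which gives the 4β-formyl (C19) isomer. C2 and C3 form as mixtures and are removed in step 16. The step needs the carbanion to add to the aldehyde before it is protonated, which the aprotic medium, the absence of OH groups in 19 and the six-membered chair closure are meant to secure.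

**Step 15**
Reactants: 22 the hydroxy sulfone aldehyde
Product: 23 15-(tert-butyldimethylsilyloxy)-8,8-ethylenedioxy-3-hydroxy-2-(phenylsulfonyl)-17-norlabdan-19-oic acid
Conditions: NaClO2, NaH2PO4, 2-methyl-2-butene, t-BuOH/H2O, 0 °C to rt
Reagents that add atoms: sodium chlorite, [Na+].[O-]Cl=O
Why: Pinnick oxidation of the hindered, non-enolizable C19 aldehyde to the acid under buffered conditions that spare ketal, silyl ether and the β-hydroxy sulfone.

**Step 16**
Reactants: 23 the hydroxy sulfone acid
Product: 25 15-(tert-butyldimethylsilyloxy)-8,8-ethylenedioxy-17-norlabd-2-en-19-oic acid, via acetate 24 (not isolated)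
Conditions: Ac2O, DMAP, pyridine, rt; then Na(Hg), Na2HPO4, MeOH/THF, −20 °C; acidic work-up
Reagents that add atoms: none
Why: Julia–Lythgoe reductive elimination of the β-acetoxy sulfone, which is stereoconvergent and so removes both the C2 sulfone and the C3 oxygen from either diastereomer to give the C2=C3 alkene.

**Step 17**
Reactants: 25 the Δ2 acid
Product: 26 15-(tert-butyldimethylsilyloxy)-8,8-ethylenedioxy-17-norlabdan-19-oic acid
Conditions: H2 (1 atm), Pd/C, EtOAc, rt
Reagents that add atoms: none
Why: Catalytic hydrogenation of the only alkene, a cis-disubstituted ring double bond, which creates no stereocenter and is done before the methylidene is introduced.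

**Step 18**
Reactants: 26 the saturated ketal acid
Product: 27 15-hydroxy-8-oxo-17-norlabdan-19-oic acid
Conditions: 2 M HCl, THF, rt
Reagents that add atoms: water, O
Why: Acid hydrolysis removes the dioxolane and the primary silyl ether together, and C9 next to the new ketone stays in (or equilibrates to) the equatorial side-chain configuration, which is the natural one.

**Step 19**
Reactants: 27 the hydroxy keto acid
Product: 28 15-hydroxylabd-8(17)-en-19-oic acid (imbricatolic acid)
Conditions: Ph3PCH3Br (5 equiv), KOt-Bu, THF/toluene, rt to 60 °C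
Reagents that add atoms: methyltriphenylphosphonium bromide, C[P+](c1ccccc1)(c1ccccc1)c1ccccc1.[Br-]
Why: Wittig methylenation of the hindered C8 ketone with excess ylide, the carboxylate and alkoxide being spectators and any C9 epimerization under the basic conditions leading to the desired equatorial isomer.

**Step 20**
Reactants: 28 imbricatolic acid
Product: 29 15-acetoxylabd-8(17)-en-19-oic acid (target)
Conditions: Ac2O, pyridine, DMAP (cat.), CH2Cl2, 0 °C to rt; aq. NaHCO3 work-up
Reagents that add atoms: acetic anhydride, CC(=O)OC(C)=O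
Why: Acetylation of the primary alcohol; any mixed anhydride at the hindered C19 acid is hydrolysed on aqueous work-up.

**Compound list**
1 | methyl (R)-3-methylglutarate [(3R)-5-methoxy-3-methyl-5-oxopentanoic acid] | COC(=O)C[C@H](C)CC(=O)O | starting material
2 | methyl (3R)-5-hydroxy-3-methylpentanoate | COC(=O)C[C@H](C)CCO | intermediate
3 | methyl (3R)-5-(tert-butyldimethylsilyloxy)-3-methylpentanoate | COC(=O)C[C@H](C)CCO[Si](C)(C)C(C)(C)C | intermediate
4 | (3S)-5-(tert-butyldimethylsilyloxy)-3-methylpentan-1-ol | OCC[C@H](C)CCO[Si](C)(C)C(C)(C)C | intermediate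
5 | tert-butyl{[(3R)-5-iodo-3-methylpentyl]oxy}dimethylsilane | ICC[C@H](C)CCO[Si](C)(C)C(C)(C)C | intermediate
6 | rac-cyclohex-2-en-1-yl acetate | CC(=O)OC1C=CCCC1 | starting material
7 | dimethyl methylmalonate | COC(=O)C(C)C(=O)OC | starting material
8 | dimethyl 2-[(1R)-cyclohex-2-en-1-yl]-2-methylmalonate | COC(=O)C(C)(C(=O)OC)[C@H]1C=CCCC1 | intermediate
9 | dimethyl 2-methyl-2-[(1R)-4-oxocyclohex-2-en-1-yl]malonate | COC(=O)C(C)(C(=O)OC)[C@H]1C=CC(=O)CC1 | intermediate
10 | dimethyl 2-methyl-2-[(1R,2S)-2-methyl-4-(trimethylsilyloxy)cyclohex-3-en-1-yl]malonate (not isolated) | COC(=O)C(C)(C(=O)OC)[C@H]1[C@H](C)C=C(O[Si](C)(C)C)CC1 | intermediate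
11 | dimethyl 2-methyl-2-[(1R)-2-methyl-4-oxocyclohex-2-en-1-yl]malonate | COC(=O)C(C)(C(=O)OC)[C@H]1C(C)=CC(=O)CC1 | intermediate
12 | dimethyl 2-[(1S)-3-iodo-2-methyl-4-oxocyclohex-2-en-1-yl]-2-methylmalonate | COC(=O)C(C)(C(=O)OC)[C@H]1C(C)=C(I)C(=O)CC1 | intermediate
13 | [(3R)-5-(tert-butyldimethylsilyloxy)-3-methylpentyl]zinc iodide (not isolated) | I[Zn]CC[C@H](C)CCO[Si](C)(C)C(C)(C)C | intermediate
14 | dimethyl 2-[(1R)-3-[(3S)-5-(tert-butyldimethylsilyloxy)-3-methylpentyl]-2-methyl-4-oxocyclohex-2-en-1-yl]-2-methylmalonate | COC(=O)C(C)(C(=O)OC)[C@H]1C(C)=C(CC[C@H](C)CCO[Si](C)(C)C(C)(C)C)C(=O)CC1 | intermediate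
15 | potassium dienolate of 14 (O– on C8, C8=C9, C10=C20) (not isolated) | COC(=O)C(C)(C(=O)OC)[C@H]1C(=C)C(CC[C@H](C)CCO[Si](C)(C)C(C)(C)C)=C([O-])CC1.[K+] | intermediate
16 | dimethyl 2-[(1R,3R)-3-[(3S)-5-(tert-butyldimethylsilyloxy)-3-methylpentyl]-2-methylidene-4-oxocyclohexyl]-2-methylmalonate | COC(=O)C(C)(C(=O)OC)[C@H]1C(=C)[C@@H](CC[C@H](C)CCO[Si](C)(C)C(C)(C)C)C(=O)CC1 | intermediate
17 | dimethyl 2-[(6R,8R)-6-[(3S)-5-(tert-butyldimethylsilyloxy)-3-methylpentyl]-7-methylidene-1,4-dioxaspiro[4.5]decan-8-yl]-2-methylmalonate | COC(=O)C(C)(C(=O)OC)[C@H]1C(=C)[C@@H](CC[C@H](C)CCO[Si](C)(C)C(C)(C)C)C2(OCCO2)CC1 | intermediate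
18 | 2-[(6R,8R)-6-[(3S)-5-(tert-butyldimethylsilyloxy)-3-methylpentyl]-7-methylidene-1,4-dioxaspiro[4.5]decan-8-yl]-2-methylpropane-1,3-diol | OCC(C)(CO)[C@H]1C(=C)[C@@H](CC[C@H](C)CCO[Si](C)(C)C(C)(C)C)C2(OCCO2)CC1 | intermediate
19 | 2-[(6R,8R)-6-[(3S)-5-(tert-butyldimethylsilyloxy)-3-methylpentyl]-7-methylidene-1,4-dioxaspiro[4.5]decan-8-yl]-2-methylpropanedial | O=CC(C)(C=O)[C@H]1C(=C)[C@@H](CC[C@H](C)CCO[Si](C)(C)C(C)(C)C)C2(OCCO2)CC1 | intermediate
20 | phenyl vinyl sulfone | C=CS(=O)(=O)c1ccccc1 | starting material
21 | α-sulfonyl carbanion of the conjugate adduct of 19 and 20 (C10 quaternary, new methyl cis to the C5 and C9 substituents) (not isolated) | O=CC(C)(C=O)[C@H]1[C@](C)(C[CH-]S(=O)(=O)c2ccccc2)[C@@H](CC[C@H](C)CCO[Si](C)(C)C(C)(C)C)C3(OCCO3)CC1 | intermediate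
22 | (13S)-15-(tert-butyldimethylsilyloxy)-8,8-ethylenedioxy-3-hydroxy-2-(phenylsulfonyl)-17-norlabdan-19-al (4β-CHO, 5α-H, 9α-H, 10β-CH3; C2 and C3 as mixtures) | O1CCOC12CC[C@@H]3[C@](C)(CC(S(=O)(=O)c4ccccc4)C(O)[C@]3(C)C=O)[C@H]2CC[C@H](C)CCO[Si](C)(C)C(C)(C)C | intermediate
23 | (13S)-15-(tert-butyldimethylsilyloxy)-8,8-ethylenedioxy-3-hydroxy-2-(phenylsulfonyl)-17-norlabdan-19-oic acid | O1CCOC12CC[C@@H]3[C@](C)(CC(S(=O)(=O)c4ccccc4)C(O)[C@]3(C)C(=O)O)[C@H]2CC[C@H](C)CCO[Si](C)(C)C(C)(C)C | intermediate
24 | (13S)-3-acetoxy-15-(tert-butyldimethylsilyloxy)-8,8-ethylenedioxy-2-(phenylsulfonyl)-17-norlabdan-19-oic acid (not isolated) | O1CCOC12CC[C@@H]3[C@](C)(CC(S(=O)(=O)c4ccccc4)C(OC(C)=O)[C@]3(C)C(=O)O)[C@H]2CC[C@H](C)CCO[Si](C)(C)C(C)(C)C | intermediate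
25 | (13S)-15-(tert-butyldimethylsilyloxy)-8,8-ethylenedioxy-17-norlabd-2-en-19-oic acid | O1CCOC12CC[C@@H]3[C@](C)(CC=C[C@]3(C)C(=O)O)[C@H]2CC[C@H](C)CCO[Si](C)(C)C(C)(C)C | intermediate
26 | (13S)-15-(tert-butyldimethylsilyloxy)-8,8-ethylenedioxy-17-norlabdan-19-oic acid | O1CCOC12CC[C@@H]3[C@](C)(CCC[C@]3(C)C(=O)O)[C@H]2CC[C@H](C)CCO[Si](C)(C)C(C)(C)C | intermediate
27 | (13S)-15-hydroxy-8-oxo-17-norlabdan-19-oic acid | O=C1CC[C@@H]2[C@](C)(CCC[C@]2(C)C(=O)O)[C@H]1CC[C@H](C)CCO | intermediate
28 | (13S)-15-hydroxylabd-8(17)-en-19-oic acid (imbricatolic acid) | C=C1CC[C@@H]2[C@](C)(CCC[C@]2(C)C(=O)O)[C@H]1CC[C@H](C)CCO | intermediate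
29 | (13S)-15-acetoxylabd-8(17)-en-19-oic acid (4S,5R,9S,10R,13S) | C=C1CC[C@@H]2[C@](C)(CCC[C@]2(C)C(=O)O)[C@H]1CC[C@H](C)CCOC(C)=O | target

**Count**
Total: 20 steps. Longest linear sequence: 16 steps (steps 5 to 20); the side-chain branch (steps 1 to 4) joins at step 9.

**Steps most likely to fail**

1. Step 14 (bears the label). The α-sulfonyl intermediate may be quenched by hydrogen-atom or proton transfer before ring closure. The aldolate may reopen by retro-aldol cleavage. The radical may be translocated to the side chain or the dioxolane. The acceptor may add with poor facial selectivity at C10. Fallback with known chemistry, from 19: the two bonds are made in two operations. The iron-hydride reductive olefin coupling with 20 under the usual protic conditions (Fe(acac)3, PhSiH3, EtOH/(CH2OH)2, 60 °C) stops at the protonated conjugate adduct and would give the open-chain sulfone dialdehyde F1. Deprotonation α to the sulfone with LiN(SiMe3)2 in THF at −78 °C and cold quench (sulfone carbanion addition to an aldehyde, as in the first stage of a Julia olefination) would then close ring A and return to 22.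

2. Step 10. The base may remove C5–H instead of a C20 hydrogen, which would erode the C5 configuration. The product may return to the conjugated enone on work-up. The dienolate may be acylated by a malonate ester. Fallback without strong base, from 14: acid-catalysed enol acetylation (isopropenyl acetate, TsOH, reflux) would give the exocyclic dienol acetate F2. Reduction with NaBH4 in EtOH at 0 °C (deconjugative reduction of a dienol acetate) would give the homoallylic alcohol F3. Buffered oxidation with the triacetoxy periodinane (DMP, NaHCO3, CH2Cl2) would return to 16.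

3. Step 6. Oxidation may occur at the wrong end of the allyl system (transposed enone), or over-oxidation may occur. Fallback, from 7: the oxygen at C8 is brought in with the electrophile. Desymmetrising Tsuji–Trost alkylation of the meso diester cis-cyclohex-2-ene-1,4-diyl diacetate F4 with 7 under the catalyst system of step 5 would give the cis acetoxy malonate F5. Methanolysis (K2CO3, MeOH) would give the allylic alcohol F6. Oxidation with MnO2 in CH2Cl2 would return to 9, bypassing 8.

Further compounds
F1 | step 14 | 2-[(6R,8R)-6-[(3S)-5-(tert-butyldimethylsilyloxy)-3-methylpentyl]-7-methyl-7-[2-(phenylsulfonyl)ethyl]-1,4-dioxaspiro[4.5]decan-8-yl]-2-methylpropanedial (C7 methyl cis to the C6 and C8 substituents) | O=CC(C)(C=O)[C@H]1[C@](C)(CCS(=O)(=O)c2ccccc2)[C@@H](CC[C@H](C)CCO[Si](C)(C)C(C)(C)C)C3(OCCO3)CC1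
F2 | step 10 | dimethyl 2-[(1R)-4-acetoxy-3-[(3S)-5-(tert-butyldimethylsilyloxy)-3-methylpentyl]-2-methylidenecyclohex-3-en-1-yl]-2-methylmalonate | COC(=O)C(C)(C(=O)OC)[C@H]1C(=C)C(CC[C@H](C)CCO[Si](C)(C)C(C)(C)C)=C(OC(C)=O)CC1
F3 | step 10 | dimethyl 2-[(1R,3R)-3-[(3S)-5-(tert-butyldimethylsilyloxy)-3-methylpentyl]-4-hydroxy-2-methylidenecyclohexyl]-2-methylmalonate (carbinol epimers) | COC(=O)C(C)(C(=O)OC)[C@H]1C(=C)[C@@H](CC[C@H](C)CCO[Si](C)(C)C(C)(C)C)C(O)CC1
F4 | step 6 | cis-cyclohex-2-ene-1,4-diyl diacetate (meso) | CC(=O)O[C@H]1C=C[C@@H](OC(C)=O)CC1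
F5 | step 6 | dimethyl 2-[(1R,4S)-4-acetoxycyclohex-2-en-1-yl]-2-methylmalonate | COC(=O)C(C)(C(=O)OC)[C@H]1C=C[C@@H](OC(C)=O)CC1
F6 | step 6 | dimethyl 2-[(1R,4S)-4-hydroxycyclohex-2-en-1-yl]-2-methylmalonate | COC(=O)C(C)(C(=O)OC)[C@H]1C=C[C@@H](O)CC1
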